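The butenolide ring (O1, C2 carbonyl, C3 methyl, C4 chain, C5 methylene) is cut at C3=C4 and O1–C5. This exploits the fact that C5 and C4 are simply the last two carbons of an unbranched C18 chain carrying the acetoxy stereocentre, while C2, C3 and the 3-methyl group are a pyruvate unit. A single amine-mediated aldol condensation of the C18 aldehyde (donor at its α-carbon) with pyruvic acid, followed by spontaneous lactol closure, makes both bonds and the ring at once. The precursor is (2S)-18-oxooctadecan-2-yl acetate, assembled from ω-pentadecalactone and (S)-propylene oxide, the source of the only stereocentre; borohydride reduction of the lactol finishes the synthesis.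

Key step: step 8

Remark: lactol 14 is carried on as the mixture of its two C5 epimers (each with the 2S side chain), because step 9 turns that carbon into the ring CH2; the acetate installed in step 5 is the target's own ester and serves as the only protecting group on the C-2 oxygen.

Step 1
Reactants: 1 ω-pentadecalactone
Product: 2 15-bromopentadecanoic acid
Conditions: HBr (33% in AcOH), conc. H2SO4 (cat.), 90 °C
Reagents that add atoms: hydrogen bromide, Br
Why: Acid-mediated lactone cleavage, in which bromide displaces the protonated ester oxygen at the primary ω-carbon (SN2), is the standard opening of macrolactones to ω-bromo acids.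

Step 2
Reactants: 2 15-bromopentadecanoic acid
Product: 3 15-bromopentadecan-1-ol
Conditions: BH3·THF, THF, 0 °C to rt; aqueous work-up
Reagents that add atoms: none
Why: Chemoselective borane reduction takes a free carboxylic acid to the primary alcohol through its acyloxyborane while a primary alkyl bromide is inert.

Step 3
Reactants: 3 15-bromopentadecan-1-ol
Product: 4 [(15-bromopentadecyl)oxy](tert-butyl)dimethylsilane
Conditions: TBSCl, imidazole, DMF, rt
Reagents that add atoms: tert-butyldimethylsilyl chloride, CC(C)(C)[Si](C)(C)Cl
Why: Imidazole-promoted silylation of a primary alcohol should be clean, and the TBS ether tolerates Grignard formation and is later removable without touching an acetate.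

Step 4
Reactants: 4 [(15-bromopentadecyl)oxy](tert-butyl)dimethylsilane; 5 (S)-propylene oxide
Product: 7 (2S)-18-[(tert-butyldimethylsilyl)oxy]octadecan-2-ol, via [15-(tert-butyldimethylsilyloxy)pentadecyl]magnesium bromide 6 (not isolated)
Conditions: Mg turnings, I2 (cat.), THF, 45 °C; then CuI (10 mol %), 5 (1.3 equiv), THF, −30 to 0 °C; sat. aq. NH4Cl
Reagents that add atoms: none
Why: Copper-catalysed Grignard opening of a terminal epoxide occurs by SN2 attack at the unsubstituted CH2, so no bond at the stereocentre of 5 is touched and C-2 of 7 keeps the S configuration.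

Step 5
Reactants: 7 (2S)-18-[(tert-butyldimethylsilyl)oxy]octadecan-2-ol
Product: 8 (2S)-18-[(tert-butyldimethylsilyl)oxy]octadecan-2-yl acetate
Conditions: Ac2O, pyridine, DMAP (cat.), CH2Cl2, rt
Reagents that add atoms: acetic anhydride, CC(=O)OC(C)=O
Why: DMAP-catalysed acylation of a secondary alcohol forms only the O–acyl bond, so the S configuration is retained.

Step 6
Reactants: 8 (2S)-18-[(tert-butyldimethylsilyl)oxy]octadecan-2-yl acetate
Product: 9 (2S)-18-hydroxyoctadecan-2-yl acetate
Conditions: HF·pyridine, THF, 0 °C to rt
Reagents that add atoms: none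
Why: Fluoride-driven desilylation under mildly acidic conditions cleaves the primary TBS ether and leaves the secondary acetate, which is remote and cannot migrate, untouched.

Step 7
Reactants: 9 (2S)-18-hydroxyoctadecan-2-yl acetate
Product: 10 (2S)-18-oxooctadecan-2-yl acetate
Conditions: TEMPO (10 mol %), PhI(OAc)2 (1.1 equiv), CH2Cl2, rt
Reagents that add atoms: none
Why: Oxoammonium (TEMPO/PhI(OAc)2) oxidation of a primary alcohol stops at the aldehyde in anhydrous CH2Cl2 and is neutral enough for the acetate and the α-CH2.

Step 8
Reactants: 10 (2S)-18-oxooctadecan-2-yl acetate; 11 pyruvic acid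
Product: 14 (2S)-16-(2-hydroxy-4-methyl-5-oxo-2,5-dihydrofuran-3-yl)hexadecan-2-yl acetate as both lactol epimers, via morpholine enamine 12 (not isolated), via open-chain Z-formylacrylic acid 13 (not isolated)
Conditions: 11 (3 equiv), morpholine hydrochloride (1.2 equiv), 1,4-dioxane/H2O (10:1), 10 added over 2 h at 70 °C, then reflux
Reagents that add atoms: none
Why: Morpholinium chloride converts the aldehyde reversibly into enamine 12, whose β-carbon (chain C-17, future ring C4) adds to the keto carbonyl of 11 (future C3), and dehydration through the conjugated iminium followed by hydrolysis gives formylacrylic acid 13. The isomer of 13 with CHO and CO2H cis closes by 5-exo-trig addition of the carboxyl oxygen to the aldehyde carbon (O1–C5), while the trans isomer is returned to the cis one through reversible iminium/dienamine formation, so ring closure drains the equilibrium. The closest known reaction type is the amine-salt-mediated aldol condensation of enolisable aldehydes with 2-oxo acids (glyoxylic acid being the usual partner) to 5-hydroxybutenolides. The only new stereocentre, lactol carbon C5, forms without control as both epimers and is deleted in step 9, and the remote C-2 acetoxy centre is not involved. The step needs cross-selectivity (aldehyde as donor, pyruvate ketone as acceptor) over aldehyde self-aldol and pyruvate self-condensation; this is secured because the secondary amine forms an enamine much faster with the unhindered aldehyde than with the keto acid, and because slow addition into excess 11 keeps the aldehyde dilute next to the most electrophilic carbonyl present. Substituent positions are fixed because 10 has a single enolisable CH2 and 11 already carries the C3 methyl, and the weakly acidic medium should leave the secondary acetate in place.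

Step 9
Reactants: 14 (2S)-16-(2-hydroxy-4-methyl-5-oxo-2,5-dihydrofuran-3-yl)hexadecan-2-yl acetate
Product: 16 (2S)-16-(4-methyl-5-oxo-2,5-dihydrofuran-3-yl)hexadecan-2-yl acetate, via Z-hydroxy acid 15 (not isolated)
Conditions: NaBH4 (1.5 equiv), THF/EtOH (4:1), 0 °C; then 1 M HCl to pH 1–2, rt
Reagents that add atoms: none
Why: In the basic borohydride medium lactol 14 is in ring-chain equilibrium with the sodium carboxylate of its open formyl-acid tautomer (the conjugate base of 13 from step 8), whose aldehyde is reduced by 1,2-hydride addition, and acidification lets Z-hydroxy acid 15 lactonise by 5-exo-trig closure, which turns the lactol carbon into the ring CH2, while the acetate is inert to NaBH4 at 0 °C.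

Compound list
1 | ω-pentadecalactone (oxacyclohexadecan-2-one) | O=C1CCCCCCCCCCCCCCO1 | starting material
2 | 15-bromopentadecanoic acid | OC(=O)CCCCCCCCCCCCCCBr | intermediate
3 | 15-bromopentadecan-1-ol | OCCCCCCCCCCCCCCCBr | intermediate
4 | [(15-bromopentadecyl)oxy](tert-butyl)dimethylsilane | CC(C)(C)[Si](C)(C)OCCCCCCCCCCCCCCCBr | intermediate
5 | (S)-propylene oxide [(2S)-2-methyloxirane] | C[C@H]1CO1 | starting material
6 | [15-(tert-butyldimethylsilyloxy)pentadecyl]magnesium bromide | CC(C)(C)[Si](C)(C)OCCCCCCCCCCCCCCC[Mg]Br | intermediate
7 | (2S)-18-[(tert-butyldimethylsilyl)oxy]octadecan-2-ol | C[C@H](O)CCCCCCCCCCCCCCCCO[Si](C)(C)C(C)(C)C | intermediate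
8 | (2S)-18-[(tert-butyldimethylsilyl)oxy]octadecan-2-yl acetate | CC(=O)O[C@@H](C)CCCCCCCCCCCCCCCCO[Si](C)(C)C(C)(C)C | intermediate
9 | (2S)-18-hydroxyoctadecan-2-yl acetate | CC(=O)O[C@@H](C)CCCCCCCCCCCCCCCCO | intermediate
10 | (2S)-18-oxooctadecan-2-yl acetate | CC(=O)O[C@@H](C)CCCCCCCCCCCCCCCC=O | intermediate
11 | pyruvic acid | CC(=O)C(=O)O | starting material
12 | (2S,17E)-18-(morpholin-4-yl)octadec-17-en-2-yl acetate | CC(=O)O[C@@H](C)CCCCCCCCCCCCCC/C=C/N1CCOCC1 | intermediate
13 | (2Z,18S)-18-acetoxy-3-formyl-2-methylnonadec-2-enoic acid | CC(=O)O[C@@H](C)CCCCCCCCCCCCCC/C(C=O)=C(\C)C(=O)O | intermediate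
14 | (2S)-16-(2-hydroxy-4-methyl-5-oxo-2,5-dihydrofuran-3-yl)hexadecan-2-yl acetate (both lactol epimers) | CC(=O)O[C@@H](C)CCCCCCCCCCCCCCC1=C(C)C(=O)OC1O | intermediate
15 | (2Z,18S)-18-acetoxy-3-(hydroxymethyl)-2-methylnonadec-2-enoic acid | CC(=O)O[C@@H](C)CCCCCCCCCCCCCC/C(CO)=C(\C)C(=O)O | intermediate
16 | (2S)-16-(4-methyl-5-oxo-2,5-dihydrofuran-3-yl)hexadecan-2-yl acetate | CC(=O)O[C@@H](C)CCCCCCCCCCCCCCC1=C(C)C(=O)OC1 | target

Total step count: 9. Longest linear sequence: 9 steps (1 to 16); 5 and 11 enter as purchased building blocks.

Steps most likely to fail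

Step 8. The cross-aldol may lose direction: self-condensation of the aldehyde through its enamine, self-condensation of pyruvic acid, or attack of the pyruvate enol on the aldehyde could all divert material. The fallback builds the same C3=C4 bond by ring-closing metathesis instead; it sets out from aldehyde 10 and comes back to the route at target 16. α-Methylenation of 10 (37% aq. HCHO, pyrrolidine and propionic acid, 10 mol % each, i-PrOH, 45 °C) should give (2S)-17-methylidene-18-oxooctadecan-2-yl acetate F1. Luche reduction (NaBH4, CeCl3·7H2O, MeOH, 0 °C) should give the allylic alcohol (2S)-18-hydroxy-17-methylideneoctadecan-2-yl acetate F2. Acylation with methacryloyl chloride (Et3N, DMAP, CH2Cl2, 0 °C) should give the diene ester (17S)-17-(acetyloxy)-2-methylideneoctadecyl 2-methylprop-2-enoate F3. Ring-closing metathesis (second-generation Grubbs catalyst, toluene, 80–100 °C, ethene swept out) should then close the tetrasubstituted butenolide 16; the carbon added in the methylenation leaves as ethene.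

Step 4. Sluggish initiation of the long-chain Grignard reagent, Wurtz homocoupling, and halide-mediated opening of the epoxide to a halohydrin could erode the yield. The fallback replaces the Grignard reagent by a sulfone-stabilised carbanion; it sets out from bromide 4 and comes back at alcohol 7. Displacement with PhSO2Na (DMF, 60 °C) should give tert-butyl(dimethyl){[15-(phenylsulfonyl)pentadecyl]oxy}silane F4. Deprotonation (n-BuLi, THF, −78 °C) and opening of (S)-propylene oxide 5 at its CH2 terminus (BF3·OEt2) should give (2S)-18-[(tert-butyldimethylsilyl)oxy]-4-(phenylsulfonyl)octadecan-2-ol F5 as both C-4 epimers, with the S carbinol centre again taken unchanged from 5. Reductive desulfonylation (Na(Hg), Na2HPO4, MeOH, −20 °C) should then give 7.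

Step 9. Ethoxide and alkoxyborate formed during the reduction may transesterify the secondary acetate, giving a mixture of acetylated and free alcohol. The fallback gives up protecting the ester and reinstalls it at the end; it sets out from lactol 14 and comes back at target 16. Reduction in methanol followed by acid methanolysis in the same flask (NaBH4, MeOH, 0 °C; then HCl in MeOH, 40 °C) should give the deacetylated butenolide 4-[(15S)-15-hydroxyhexadecyl]-3-methylfuran-2(5H)-one F6. Acetylation (Ac2O, pyridine, DMAP, CH2Cl2, rt) should then return 16 with the S centre untouched.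

Further compounds
F1 | step 8 | (2S)-17-methylidene-18-oxooctadecan-2-yl acetate | CC(=O)O[C@@H](C)CCCCCCCCCCCCCCC(=C)C=O
F2 | step 8 | (2S)-18-hydroxy-17-methylideneoctadecan-2-yl acetate | CC(=O)O[C@@H](C)CCCCCCCCCCCCCCC(=C)CO
F3 | step 8 | (17S)-17-(acetyloxy)-2-methylideneoctadecyl 2-methylprop-2-enoate | CC(=O)O[C@@H](C)CCCCCCCCCCCCCCC(=C)COC(=O)C(C)=C
F4 | step 4 | tert-butyl(dimethyl){[15-(phenylsulfonyl)pentadecyl]oxy}silane | CC(C)(C)[Si](C)(C)OCCCCCCCCCCCCCCCS(=O)(=O)c1ccccc1
F5 | step 4 | (2S)-18-[(tert-butyldimethylsilyl)oxy]-4-(phenylsulfonyl)octadecan-2-ol (both C-4 epimers) | C[C@H](O)CC(CCCCCCCCCCCCCCO[Si](C)(C)C(C)(C)C)S(=O)(=O)c1ccccc1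
F6 | step 9 | 4-[(15S)-15-hydroxyhexadecyl]-3-methylfuran-2(5H)-one | C[C@H](O)CCCCCCCCCCCCCCC1=C(C)C(=O)OC1
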